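**Retrosynthetic overview**
- The γ-butyrolactone (O1, C2, C3, C4, C5) is the only ring to be made. It is cut at O1–C5 and C3–C4 into a C4=C5 alkenyl sulfoxide that carries the C4 benzyl group and a ketene (O1–C2–C3) that carries the C3 benzyl group.
- Enabling feature: O1–C2(=O)–C3 is a ketene in disguise, and the unsubstituted C5H2 can pass through the thioacetal oxidation level. C4=C5 can therefore be a (Z)-alkenyl p-tolyl sulfoxide whose sulfur stereocentre is relayed to C4 and then removed.
- After the lactone-forming step, the C3 chlorine and the C5 sulfur are reduced off and C3 is equilibrated to the trans (3R,4R) lactone.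
- Both halves come from 3,4,5-trimethoxybenzyl bromide: propargylation, Andersen sulfinylation and Z-selective semihydrogenation give the sulfoxide; dichloroacetate alkylation gives the ketene precursor.

Key step: step 7

Remark (assumption on stereochemistry): the sense of sulfur-to-carbon chirality transfer in step 7 is taken from the accepted transition-state model for ketene lactonization of (Z)-alkenyl sulfoxides (sulfur lone pair syn to the cis substituent, p-tolyl anti, enolate delivered on the oxygen-bearing face); on this model (R)-sulfur with (Z)-geometry gives the (4R) centre of the target.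
Remark (assumption on supply): 3,4,5-trimethoxybenzyl bromide is taken as a purchasable reagent.

**Step 1**
Reactants: 1 5-(bromomethyl)-1,2,3-trimethoxybenzene; 2 ethynylmagnesium bromide
Product: 3 1,2,3-trimethoxy-5-(prop-2-yn-1-yl)benzene
Conditions: 2 (excess), CuCl (10 mol %), THF, 0 °C to reflux
Reagents that add atoms: none
Why: Copper-catalysed cross-coupling of a benzylic bromide with an alkynyl Grignard reagent should give the skipped aryl alkyne, the excess of 2 suppressing double benzylation; no stereocentre is formed.

**Step 2**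
Reactants: 3 1,2,3-trimethoxy-5-(prop-2-yn-1-yl)benzene; 4 (1R,2S,5R)-(−)-menthyl (S)-p-toluenesulfinate
Product: 6 (S)-1,2,3-trimethoxy-5-[3-(p-tolylsulfinyl)prop-2-yn-1-yl]benzene, via alkynylmagnesium bromide 5 (not isolated)
Conditions: EtMgBr, THF, 0 °C to rt; then added to 4, toluene, −20 °C; aq. NH4Cl
Reagents that add atoms: none
Why: Andersen sulfoxide synthesis: the alkynyl Grignard reagent should displace menthoxide from sulfur with clean inversion, which installs the only external stereocentre of the route, and inverse addition at low temperature protects the acidic propargylic CH2.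

**Step 3**
Reactants: 6 (S)-1,2,3-trimethoxy-5-[3-(p-tolylsulfinyl)prop-2-yn-1-yl]benzene
Product: 7 (R,Z)-1,2,3-trimethoxy-5-[3-(p-tolylsulfinyl)prop-2-en-1-yl]benzene
Conditions: H2 (1 atm), RhCl(PPh3)3 (5 mol %), benzene, rt
Reagents that add atoms: none
Why: Homogeneous syn-hydrogenation of a 1-alkynyl sulfoxide should stop at the (Z)-alkenyl sulfoxide under neutral conditions that leave the sulfur configuration and the skipped CH2 untouched (the descriptor changes from S to R only through the priority change of the carbon ligand).

**Step 4**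
Reactants: 8 methyl dichloroacetate; 1 5-(bromomethyl)-1,2,3-trimethoxybenzene
Product: 10 methyl 2,2-dichloro-3-(3,4,5-trimethoxyphenyl)propanoate, via lithium dichloroester enolate 9 (not isolated)
Conditions: LiN(SiMe3)2, THF, −78 °C; then 1, DMPU, −78 to −30 °C
Reagents that add atoms: none
Why: Ester enolate alkylation (SN2) of the dichloroacetate enolate, which is stable at low temperature, with a reactive benzylic bromide should give the α,α-dichloro ester; no stereocentre is formed.

**Step 5**
Reactants: 10 methyl 2,2-dichloro-3-(3,4,5-trimethoxyphenyl)propanoate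
Product: 11 2,2-dichloro-3-(3,4,5-trimethoxyphenyl)propanoic acid
Conditions: LiOH·H2O, THF/H2O, 0 °C; then 1 M HCl
Reagents that add atoms: lithium hydroxide, [Li+].[OH-]
Why: Saponification of an activated ester should be fast at 0 °C, and the carboxylate formed resists loss of HCl.

**Step 6**
Reactants: 11 2,2-dichloro-3-(3,4,5-trimethoxyphenyl)propanoic acid
Product: 12 2,2-dichloro-3-(3,4,5-trimethoxyphenyl)propanoyl chloride
Conditions: (COCl)2, DMF (cat.), CH2Cl2, 0 °C to rt; used crude
Reagents that add atoms: oxalyl chloride, ClC(=O)C(=O)Cl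
Why: Acid chloride formation through the chloroiminium intermediate should proceed under mild, Lewis-acid-free conditions that spare the electron-rich arene.

**Step 7**
Reactants: 7 (R,Z)-1,2,3-trimethoxy-5-[3-(p-tolylsulfinyl)prop-2-en-1-yl]benzene; 12 2,2-dichloro-3-(3,4,5-trimethoxyphenyl)propanoyl chloride
Product: 15 (4S)-3-chloro-5-(p-tolylsulfanyl)-3,4-bis(3,4,5-trimethoxybenzyl)dihydrofuran-2(3H)-one (epimers at C3 and C5), via chloro(3,4,5-trimethoxybenzyl)ketene 13 (not isolated), via acyloxysulfonium enolate 14 (not isolated)
Conditions: Zn(Cu) couple (excess), Et2O, reflux; 12 (excess) added slowly to 7 and the couple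
Reagents that add atoms: none
Why: Proposed new method: Zn(Cu) removes the acyl and one α-chlorine of 12 to give ketene 13, the sulfinyl oxygen of 7 adds to its central carbon to give the acyloxysulfonium enolate 14, a charge-accelerated [3,3]-sigmatropic shift joins the enolate carbon (C3) to C4 with cleavage of the S–O bond, and the freed carboxylate adds to the thionium carbon C5 (additive Pummerer reaction), so that C3–C4 and O1–C5 are made in one operation as a formal (3+2) cycloaddition. The closest known reaction type is the lactonization of alkenyl sulfoxides with dichloroketene generated from Cl3CCOCl and Zn(Cu); new here is the ketene, in which one chlorine is replaced by the 3,4,5-trimethoxybenzyl group while the remaining α-chlorine keeps the ketene electrophilic enough for O-acylation and stabilises the enolate. The lactone ring is closed in the 5-exo-trig mode by attack of carboxylate oxygen on the C5=S+ bond. C4 is controlled by the sulfur stereocentre: allylic 1,3-strain in the (Z)-alkenyl acyloxysulfonium holds the sulfur lone pair syn to the cis CH2Ar group and the p-tolyl group anti, so the enolate reaches only the oxygen-bearing face and (R)-sulfur maps onto the C4 configuration of the target (the descriptor reads 4S in 15 only because chlorine raises the priority of C3); C3 and C5 arise without control, which is harmless because C5 becomes CH2 in step 8 and C3 is re-set in steps 8 and 9. The step needs O-acylation of the sulfoxide to outrun ketene oligomerisation, (2+2) addition and ring acylation by 12, which slow addition, the electron-poor sulfinyl alkene and ether-solvated ZnCl2 should secure, while the regiochemistry (carbon to C4, oxygen to C5) is fixed by the six-membered array.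

**Step 8**
Reactants: 15 (4S)-3-chloro-5-(p-tolylsulfanyl)-3,4-bis(3,4,5-trimethoxybenzyl)dihydrofuran-2(3H)-one
Product: 16 (4R)-3,4-bis(3,4,5-trimethoxybenzyl)dihydrofuran-2(3H)-one (C3 epimers)
Conditions: Bu3SnH (excess), AIBN (cat.), toluene, reflux
Reagents that add atoms: none
Why: Radical chain reduction: the stannyl radical should abstract the tertiary α-carbonyl chlorine and cleave the C5–S bond of the O,S-acetal, each carbon radical being quenched by Bu3SnH; C4 is untouched and hydrogen delivery anti to the C4 substituent should favour the cis C3 epimer.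

**Step 9**
Reactants: 16 (4R)-3,4-bis(3,4,5-trimethoxybenzyl)dihydrofuran-2(3H)-one (C3 epimers)
Product: 17 (3R,4R)-3,4-bis(3,4,5-trimethoxybenzyl)dihydrofuran-2(3H)-one, (−)-cubebininolide
Conditions: DBU (cat.), toluene, 80 °C
Reagents that add atoms: none
Why: Base-mediated epimerisation through the lactone enolate under thermodynamic control should converge on the more stable trans-2,3-dibenzyl lactone, so C3 becomes R relative to the fixed, non-enolisable (4R) centre.

**Compound list**
1 | 5-(bromomethyl)-1,2,3-trimethoxybenzene (3,4,5-trimethoxybenzyl bromide) | COc1cc(CBr)cc(OC)c1OC | starting material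
2 | ethynylmagnesium bromide | C#C[Mg]Br | starting material
3 | 1,2,3-trimethoxy-5-(prop-2-yn-1-yl)benzene | COc1cc(CC#C)cc(OC)c1OC | intermediate
4 | (1R,2S,5R)-(−)-menthyl (S)-p-toluenesulfinate | C[C@@H]1CC[C@H]([C@@H](C1)O[S@](=O)c2ccc(C)cc2)C(C)C | starting material
5 | [3-(3,4,5-trimethoxyphenyl)prop-1-yn-1-yl]magnesium bromide | COc1cc(CC#C[Mg]Br)cc(OC)c1OC | intermediate
6 | (S)-1,2,3-trimethoxy-5-[3-(p-tolylsulfinyl)prop-2-yn-1-yl]benzene | COc1cc(CC#C[S@@](=O)c2ccc(C)cc2)cc(OC)c1OC | intermediate
7 | (R,Z)-1,2,3-trimethoxy-5-[3-(p-tolylsulfinyl)prop-2-en-1-yl]benzene | COc1cc(C/C=C\[S@@](=O)c2ccc(C)cc2)cc(OC)c1OC | intermediate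
8 | methyl dichloroacetate | COC(=O)C(Cl)Cl | starting material
9 | lithium enolate of methyl dichloroacetate | COC(O[Li])=C(Cl)Cl | intermediate
10 | methyl 2,2-dichloro-3-(3,4,5-trimethoxyphenyl)propanoate | COC(=O)C(Cl)(Cl)Cc1cc(OC)c(OC)c(OC)c1 | intermediate
11 | 2,2-dichloro-3-(3,4,5-trimethoxyphenyl)propanoic acid | OC(=O)C(Cl)(Cl)Cc1cc(OC)c(OC)c(OC)c1 | intermediate
12 | 2,2-dichloro-3-(3,4,5-trimethoxyphenyl)propanoyl chloride | ClC(=O)C(Cl)(Cl)Cc1cc(OC)c(OC)c(OC)c1 | intermediate
13 | chloro(3,4,5-trimethoxybenzyl)ketene | O=C=C(Cl)Cc1cc(OC)c(OC)c(OC)c1 | intermediate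
14 | acyloxysulfonium enolate (zwitterion from 7 and 13, sulfur configuration retained) | COc1cc(C/C=C\[S@@+](OC([O-])=C(Cl)Cc2cc(OC)c(OC)c(OC)c2)c2ccc(C)cc2)cc(OC)c1OC | intermediate
15 | (4S)-3-chloro-5-(p-tolylsulfanyl)-3,4-bis(3,4,5-trimethoxybenzyl)dihydrofuran-2(3H)-one, epimers at C3 and C5 | COc1cc(C[C@H]2C(Sc3ccc(C)cc3)OC(=O)C2(Cl)Cc2cc(OC)c(OC)c(OC)c2)cc(OC)c1OC | intermediate
16 | (4R)-3,4-bis(3,4,5-trimethoxybenzyl)dihydrofuran-2(3H)-one, C3 epimers | COc1cc(C[C@H]2COC(=O)C2Cc2cc(OC)c(OC)c(OC)c2)cc(OC)c1OC | intermediate
17 | (3R,4R)-3,4-bis(3,4,5-trimethoxybenzyl)dihydrofuran-2(3H)-one, (−)-cubebininolide | COc1cc(C[C@H]2COC(=O)[C@@H]2Cc2cc(OC)c(OC)c(OC)c2)cc(OC)c1OC | target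

**Step count and risks**
Total step count: 9. Longest linear sequence: 6 steps (1, 2, 3, 7, 8, 9; the branch 4, 5, 6, 7, 8, 9 is equally long).

Steps most likely to fail:

1. Step 7 (Proposed new method). The monochloro ketene may oligomerise, or the acid chloride may acylate its own arene, before the sulfinyl oxygen captures the ketene; the zwitterion may also collapse by simple Pummerer-type deoxygenation instead of the [3,3] shift. The fallback uses known chemistry, sets out from 7 and comes back at 17. Sulfoxide 7 would be treated with dichloroketene made in the flask from trichloroacetyl chloride and Zn(Cu) couple in refluxing Et2O, the established lactonization of alkenyl sulfoxides, to give (4S)-3,3-dichloro-5-(p-tolylsulfanyl)-4-(3,4,5-trimethoxybenzyl)dihydrofuran-2(3H)-one F1. Bu3SnH and AIBN in refluxing toluene should then strip both chlorines and the sulfur to give (R)-4-(3,4,5-trimethoxybenzyl)dihydrofuran-2(3H)-one F2. Enolisation with LiN(SiMe3)2 in THF at −78 °C and alkylation with bromide 1 anti to the C4 substituent should give 17 directly. Steps 4 to 6, 8 and 9 then fall away.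

2. Step 2. The Grignard reagent may transfer a proton from the doubly activated propargylic CH2 of the product, which would lead to isomerisation to the allenyl sulfoxide and loss of material. The fallback sets out from 3 and comes back at 7, so that no alkynyl sulfoxide is ever formed. Alkyne 3 would be iodinated at its terminus (N-iodosuccinimide, AgNO3 cat., acetone) to 5-(3-iodoprop-2-yn-1-yl)-1,2,3-trimethoxybenzene F3. Diimide cis-reduction (2-nitrobenzenesulfonyl hydrazide, Et3N, THF/iPrOH) should give (Z)-5-(3-iodoprop-2-en-1-yl)-1,2,3-trimethoxybenzene F4. Iodine–magnesium exchange (iPrMgCl·LiCl, THF, 0 °C) with retention of alkene geometry should give (Z)-[3-(3,4,5-trimethoxyphenyl)prop-1-en-1-yl]magnesium chloride F5, which is sulfinylated by 4 with inversion at sulfur (Andersen synthesis, toluene, −40 °C) to give 7. Steps 2 and 3 are replaced.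

3. Step 4. The dichloroester enolate may decompose by carbenoid α-elimination or self-condensation before it is alkylated. The fallback sets out from 1 and comes back at ketene 13, the in-flask intermediate of step 7. Bromide 1 would alkylate the stabilised enolate of diethyl chloromalonate (K2CO3, DMF, rt) to give diethyl 2-chloro-2-(3,4,5-trimethoxybenzyl)malonate F6. Acidic hydrolysis and decarboxylation (aq. HCl/AcOH, reflux) should give 2-chloro-3-(3,4,5-trimethoxyphenyl)propanoic acid F7, and (COCl)2 with catalytic DMF its acid chloride, 2-chloro-3-(3,4,5-trimethoxyphenyl)propanoyl chloride F8. Dehydrochlorination of this chloride with Et3N in Et2O at low temperature, a standard entry to alkylchloroketenes, should deliver 13 in the presence of 7. Steps 4 to 6 are replaced, and step 7 is run with elimination in place of zinc dechlorination.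

**Further compounds**
F1 | step 7 | (4S)-3,3-dichloro-5-(p-tolylsulfanyl)-4-(3,4,5-trimethoxybenzyl)dihydrofuran-2(3H)-one (C5 epimers) | COc1cc(C[C@H]2C(Sc3ccc(C)cc3)OC(=O)C2(Cl)Cl)cc(OC)c1OC
F2 | step 7 | (R)-4-(3,4,5-trimethoxybenzyl)dihydrofuran-2(3H)-one | COc1cc(C[C@H]2COC(=O)C2)cc(OC)c1OC
F3 | step 2 | 5-(3-iodoprop-2-yn-1-yl)-1,2,3-trimethoxybenzene | COc1cc(CC#CI)cc(OC)c1OC
F4 | step 2 | (Z)-5-(3-iodoprop-2-en-1-yl)-1,2,3-trimethoxybenzene | COc1cc(C/C=C\I)cc(OC)c1OC
F5 | step 2 | (Z)-[3-(3,4,5-trimethoxyphenyl)prop-1-en-1-yl]magnesium chloride | COc1cc(C/C=C\[Mg]Cl)cc(OC)c1OC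
F6 | step 4 | diethyl 2-chloro-2-(3,4,5-trimethoxybenzyl)malonate | CCOC(=O)C(Cl)(Cc1cc(OC)c(OC)c(OC)c1)C(=O)OCC
F7 | step 4 | 2-chloro-3-(3,4,5-trimethoxyphenyl)propanoic acid (racemic) | OC(=O)C(Cl)Cc1cc(OC)c(OC)c(OC)c1
F8 | step 4 | 2-chloro-3-(3,4,5-trimethoxyphenyl)propanoyl chloride (racemic) | ClC(=O)C(Cl)Cc1cc(OC)c(OC)c(OC)c1
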